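The ring of the target holds a cross-conjugated diene: the tetrasubstituted ring alkene C2=C3 of the cyclohexenone and the exocyclic C1'=C2' alkene of the heptenyl chain on C2. A 1-alkenylcyclohexene is the product pattern of ring-closing enyne metathesis, so the ring is closed at C2=C3 from an acyclic 1,7-enyne: a terminal alkyne on the C1 carbinol and a 1,1-disubstituted alkene at C3, with C4, C5 and C6 set beforehand by an Evans aldol and a proline-catalysed dihydroxyacetone aldol. One ruthenium-catalysed operation forges C2=C3, closes the carbocycle and, by cross-metathesis of the resulting vinyl group in the same flask, installs the (E)-hydroxyheptenyl chain.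

Key step: step 12

Remark on numbering: C1 is the ring carbonyl carbon, C2 bears the heptenyl chain (C1', C2' onwards), C3 the hydroxymethyl group, C4 and C5 the hydroxyl groups, C6 the butenoic acid chain. The C1 carbinol carried from step 3 to step 12 is a temporary stereocentre that step 13 removes.

Step 1
Reactants: 1 (R)-4-benzyloxazolidin-2-one; 2 pent-4-enoyl chloride
Product: 4 (R)-4-benzyl-3-(pent-4-enoyl)oxazolidin-2-one, via lithium oxazolidinide 3 (not isolated)
Conditions: n-BuLi, THF, −78 °C; then 2, −78 to 0 °C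
Reagents that add atoms: none
Why: N-Acylation of the lithiated oxazolidinone with the acid chloride (loading of the Evans auxiliary) is fast at low temperature and creates no stereocentre.

Step 2
Reactants: 4 (R)-4-benzyl-3-(pent-4-enoyl)oxazolidin-2-one; 5 tert-butyl methacrylate
Product: 6 tert-butyl (E)-6-[(R)-4-benzyl-2-oxooxazolidin-3-yl]-2-methyl-6-oxohex-2-enoate
Conditions: second-generation Hoveyda–Grubbs catalyst RuCl2(H2IMes)(=CH-C6H4-2-OiPr) (5 mol %), 5 (10 equiv), CH2Cl2, 40 °C
Reagents that add atoms: none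
Why: Olefin cross-metathesis between a terminal alkene and a methacrylate ester should give the trisubstituted enoate as the E isomer, the thermodynamically favoured product of reversible metathesis, while the imide is inert.

Step 3
Reactants: 6 tert-butyl (E)-6-[(R)-4-benzyl-2-oxooxazolidin-3-yl]-2-methyl-6-oxohex-2-enoate; 7 3-(trimethylsilyl)propynal
Product: 9 tert-butyl (2E,5R,6R)-5-[(R)-4-benzyl-2-oxooxazolidine-3-carbonyl]-6-hydroxy-2-methyl-8-(trimethylsilyl)oct-2-en-7-ynoate, via Z-boron enolate 8 (not isolated)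
Conditions: Bu2BOTf, iPr2NEt, CH2Cl2, 0 °C; then 7, −78 to 0 °C; then pH 7 buffer, MeOH, H2O2
Reagents that add atoms: none
Why: Evans syn-aldol reaction, in which the Z-boron enolate 8 reacts through a Zimmerman–Traxler chair with the benzyl group of the (R)-auxiliary blocking one enolate face, which sets C6 and, syn to it, the temporary C1 carbinol.

Step 4
Reactants: 9 tert-butyl (2E,5R,6R)-5-[(R)-4-benzyl-2-oxooxazolidine-3-carbonyl]-6-hydroxy-2-methyl-8-(trimethylsilyl)oct-2-en-7-ynoate
Product: 10 tert-butyl (2E,5R,6R)-6-hydroxy-5-[methoxy(methyl)carbamoyl]-2-methyl-8-(trimethylsilyl)oct-2-en-7-ynoate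
Conditions: MeNH(OMe)·HCl, AlMe3, CH2Cl2, −20 to 0 °C
Reagents that add atoms: N,O-dimethylhydroxylamine hydrochloride, CNOC.Cl
Why: Transamidation of the β-hydroxy imide with the aluminium amide (Weinreb amide formation) is directed by the free hydroxyl group, releases the auxiliary for recovery and leaves the hindered tert-butyl enoate and both stereocentres untouched.

Step 5
Reactants: 10 tert-butyl (2E,5R,6R)-6-hydroxy-5-[methoxy(methyl)carbamoyl]-2-methyl-8-(trimethylsilyl)oct-2-en-7-ynoate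
Product: 11 tert-butyl (2E,5R,6R)-6-[(tert-butyldimethylsilyl)oxy]-5-[methoxy(methyl)carbamoyl]-2-methyl-8-(trimethylsilyl)oct-2-en-7-ynoate
Conditions: TBSOTf, 2,6-lutidine, CH2Cl2, −78 to 0 °C
Reagents that add atoms: tert-butyldimethylsilyl triflate, CC(C)(C)[Si](C)(C)OS(=O)(=O)C(F)(F)F
Why: Silyl ether formation on the propargylic alcohol prevents retro-aldol cleavage at the aldehyde stage and affects no stereocentre.

Step 6
Reactants: 11 tert-butyl (2E,5R,6R)-6-[(tert-butyldimethylsilyl)oxy]-5-[methoxy(methyl)carbamoyl]-2-methyl-8-(trimethylsilyl)oct-2-en-7-ynoate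
Product: 12 tert-butyl (2E,5R,6R)-6-[(tert-butyldimethylsilyl)oxy]-5-formyl-2-methyl-8-(trimethylsilyl)oct-2-en-7-ynoate
Conditions: iBu2AlH (DIBAL-H), THF, −78 °C
Reagents that add atoms: none
Why: Reduction of a Weinreb amide stops at the aldehyde because the chelated tetrahedral aluminium intermediate survives until work-up, and at −78 °C the hindered conjugated tert-butyl ester should not compete.

Step 7
Reactants: 12 tert-butyl (2E,5R,6R)-6-[(tert-butyldimethylsilyl)oxy]-5-formyl-2-methyl-8-(trimethylsilyl)oct-2-en-7-ynoate; 13 2,2-dimethyl-1,3-dioxan-5-one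
Product: 14 tert-butyl (2E,5S,6R)-6-[(tert-butyldimethylsilyl)oxy]-5-{(S)-hydroxy[(S)-2,2-dimethyl-5-oxo-1,3-dioxan-4-yl]methyl}-2-methyl-8-(trimethylsilyl)oct-2-en-7-ynoate
Conditions: (S)-proline (30 mol %), DMF, 4 °C
Reagents that add atoms: none
Why: Proline-catalysed direct aldol reaction (enamine catalysis), in which the ring-locked E-enamine of 13 adds to one aldehyde face in a hydrogen-bonded chair transition state to give the anti adduct, so the catalyst sets C4 and C5, and its facial preference coincides with Felkin–Anh addition to the α-branched aldehyde 12 (matched pair).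

Step 8
Reactants: 14 tert-butyl (2E,5S,6R)-6-[(tert-butyldimethylsilyl)oxy]-5-{(S)-hydroxy[(S)-2,2-dimethyl-5-oxo-1,3-dioxan-4-yl]methyl}-2-methyl-8-(trimethylsilyl)oct-2-en-7-ynoate
Product: 15 tert-butyl (2E,5R,6R)-6-[(tert-butyldimethylsilyl)oxy]-5-{(S)-[(S)-2,2-dimethyl-5-oxo-1,3-dioxan-4-yl][(triethylsilyl)oxy]methyl}-2-methyl-8-(trimethylsilyl)oct-2-en-7-ynoate
Conditions: TESOTf, 2,6-lutidine, CH2Cl2, −78 °C
Reagents that add atoms: triethylsilyl triflate, CC[Si](CC)(CC)OS(=O)(=O)C(F)(F)F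
Why: Silylation of the β-hydroxy ketone blocks retro-aldol cleavage and keeps the hydroxyl group from consuming the titanium reagent of the next step.

Step 9
Reactants: 15 tert-butyl (2E,5R,6R)-6-[(tert-butyldimethylsilyl)oxy]-5-{(S)-[(S)-2,2-dimethyl-5-oxo-1,3-dioxan-4-yl][(triethylsilyl)oxy]methyl}-2-methyl-8-(trimethylsilyl)oct-2-en-7-ynoate
Product: 16 tert-butyl (2E,5R,6R)-6-[(tert-butyldimethylsilyl)oxy]-5-{(S)-[(R)-2,2-dimethyl-5-methylidene-1,3-dioxan-4-yl][(triethylsilyl)oxy]methyl}-2-methyl-8-(trimethylsilyl)oct-2-en-7-ynoate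
Conditions: Zn, CH2Br2, TiCl4, THF; then 15 in CH2Cl2, 0 °C to rt
Reagents that add atoms: dibromomethane, BrCBr
Why: Lombardo–Takai methylenation with the zinc/titanium gem-dimetallic reagent is non-basic, so the ketone flanked by the epimerisable C4 and a β-silyloxy group should give the exocyclic methylene without epimerisation or β-elimination, and the ester is not attacked.

Step 10
Reactants: 16 tert-butyl (2E,5R,6R)-6-[(tert-butyldimethylsilyl)oxy]-5-{(S)-[(R)-2,2-dimethyl-5-methylidene-1,3-dioxan-4-yl][(triethylsilyl)oxy]methyl}-2-methyl-8-(trimethylsilyl)oct-2-en-7-ynoate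
Product: 17 tert-butyl (2E,5R,6R)-6-hydroxy-5-{(S)-hydroxy[(R)-2,2-dimethyl-5-methylidene-1,3-dioxan-4-yl]methyl}-2-methyloct-2-en-7-ynoate
Conditions: Bu4NF, THF, 0 °C to rt
Reagents that add atoms: none
Why: Fluoride cleaves the alkynyl C–Si bond and both silyl ethers in one operation, which is safe here because no base-sensitive carbonyl is left next to C4–C6.

Step 11
Reactants: 18 (R)-2-methyloxirane; 19 but-3-en-1-ylmagnesium bromide
Product: 20 (R)-hept-6-en-2-ol
Conditions: CuI (10 mol %), THF, −30 to 0 °C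
Reagents that add atoms: none
Why: Copper-catalysed Grignard opening of the epoxide at its unsubstituted carbon (SN2) leaves the stereocentre of the epoxide untouched.

Step 12
Reactants: 17 tert-butyl (2E,5R,6R)-6-hydroxy-5-{(S)-hydroxy[(R)-2,2-dimethyl-5-methylidene-1,3-dioxan-4-yl]methyl}-2-methyloct-2-en-7-ynoate; 20 (R)-hept-6-en-2-ol
Product: 22 tert-butyl (E)-4-[(6R,7R,8S,8aR)-6,8-dihydroxy-5-[(1E,6R)-6-hydroxyhept-1-en-1-yl]-2,2-dimethyl-6,7,8,8a-tetrahydro-4H-benzo[d][1,3]dioxin-7-yl]-2-methylbut-2-enoate, via 2-vinyl diene 21 (not isolated)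
Conditions: second-generation Hoveyda–Grubbs catalyst RuCl2(H2IMes)(=CH-C6H4-2-OiPr) (10 mol %), ethylene (1 atm), 1,4-benzoquinone (10 mol %), toluene, 80 °C; then argon purge, 20 (5 equiv), 40 °C
Reagents that add atoms: none
Why: Ring-closing enyne metathesis of a 1,7-enyne followed in the same flask by diene cross-metathesis, both known reaction types: the ruthenium methylidene adds to the terminal alkyne with the metal on the internal carbon C2, and the resulting vinylcarbene undergoes [2+2] cycloaddition and cycloreversion with the exocyclic methylene on C3, which forges C2=C3 and releases the methylidene again. The six-membered carbocycle closes in the exo mode of enyne metathesis, so that C2 and C3 both become ring atoms and the former alkyne terminus becomes the vinyl group on C2. No stereocentre is formed; the E geometry of C1'=C2' is set in the reversible cross-metathesis under thermodynamic control, reinforced by allylic strain between a Z substituent and the ring. The step needs exo closure (six-membered ring) over endo closure (seven-membered ring), which the shorter ring and the dioxane that holds the C3 methylene next to the chain should secure. It also needs chemoselectivity, which follows because the trisubstituted electron-poor enoate and the tetrasubstituted ring alkene do not enter metathesis, so only the terminal vinyl group of 21 reacts with 20. 1,4-Benzoquinone suppresses ruthenium hydride isomerisation of the dienylic alcohol.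

Step 13
Reactants: 22 tert-butyl (E)-4-[(6R,7R,8S,8aR)-6,8-dihydroxy-5-[(1E,6R)-6-hydroxyhept-1-en-1-yl]-2,2-dimethyl-6,7,8,8a-tetrahydro-4H-benzo[d][1,3]dioxin-7-yl]-2-methylbut-2-enoate
Product: 23 tert-butyl (E)-4-[(7S,8S,8aR)-8-hydroxy-5-[(1E,6R)-6-hydroxyhept-1-en-1-yl]-2,2-dimethyl-6-oxo-6,7,8,8a-tetrahydro-4H-benzo[d][1,3]dioxin-7-yl]-2-methylbut-2-enoate
Conditions: MnO2, CH2Cl2, rt
Reagents that add atoms: none
Why: MnO2 oxidises only allylic alcohols, so the dienylic C1 carbinol becomes the ketone while the saturated C5 and side-chain alcohols stay, and the temporary C1 stereocentre disappears.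

Step 14
Reactants: 23 tert-butyl (E)-4-[(7S,8S,8aR)-8-hydroxy-5-[(1E,6R)-6-hydroxyhept-1-en-1-yl]-2,2-dimethyl-6-oxo-6,7,8,8a-tetrahydro-4H-benzo[d][1,3]dioxin-7-yl]-2-methylbut-2-enoate
Product: 24 pestallic acid O, (E)-4-[(1S,5R,6S)-5,6-dihydroxy-4-(hydroxymethyl)-3-[(1E,6R)-6-hydroxyhept-1-en-1-yl]-2-oxocyclohex-3-en-1-yl]-2-methylbut-2-enoic acid
Conditions: CF3CO2H/H2O (9:1), 0 °C to rt
Reagents that add atoms: none
Why: Aqueous trifluoroacetic acid hydrolyses the isopropylidene acetal and cleaves the tert-butyl ester by the tert-butyl cation pathway without base, so the β-hydroxy ketone and the ketone α-stereocentre C6 (already in the more stable trans arrangement to the C5 hydroxyl) should survive.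

Compound list
1 | (R)-4-benzyloxazolidin-2-one | O=C1OC[C@@H](Cc2ccccc2)N1 | starting material
2 | pent-4-enoyl chloride | C=CCCC(=O)Cl | starting material
3 | lithium (R)-4-benzyl-2-oxooxazolidin-3-ide | [Li+].O=C1OC[C@@H](Cc2ccccc2)[N-]1 | intermediate (not isolated)
4 | (R)-4-benzyl-3-(pent-4-enoyl)oxazolidin-2-one | C=CCCC(=O)N1[C@H](Cc2ccccc2)COC1=O | intermediate
5 | tert-butyl methacrylate | C=C(C)C(=O)OC(C)(C)C | starting material
6 | tert-butyl (E)-6-[(R)-4-benzyl-2-oxooxazolidin-3-yl]-2-methyl-6-oxohex-2-enoate | C/C(=C\CCC(=O)N1[C@H](Cc2ccccc2)COC1=O)C(=O)OC(C)(C)C | intermediate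
7 | 3-(trimethylsilyl)propynal | O=CC#C[Si](C)(C)C | starting material
8 | di-n-butylboron (Z)-enolate of 6 | CCCCB(CCCC)O/C(=C\C/C=C(\C)C(=O)OC(C)(C)C)N1[C@H](Cc2ccccc2)COC1=O | intermediate (not isolated)
9 | tert-butyl (2E,5R,6R)-5-[(R)-4-benzyl-2-oxooxazolidine-3-carbonyl]-6-hydroxy-2-methyl-8-(trimethylsilyl)oct-2-en-7-ynoate | C/C(=C\C[C@@H](C(=O)N1[C@H](Cc2ccccc2)COC1=O)[C@@H](O)C#C[Si](C)(C)C)C(=O)OC(C)(C)C | intermediate
10 | tert-butyl (2E,5R,6R)-6-hydroxy-5-[methoxy(methyl)carbamoyl]-2-methyl-8-(trimethylsilyl)oct-2-en-7-ynoate | C/C(=C\C[C@@H](C(=O)N(C)OC)[C@@H](O)C#C[Si](C)(C)C)C(=O)OC(C)(C)C | intermediate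
11 | tert-butyl (2E,5R,6R)-6-[(tert-butyldimethylsilyl)oxy]-5-[methoxy(methyl)carbamoyl]-2-methyl-8-(trimethylsilyl)oct-2-en-7-ynoate | C/C(=C\C[C@@H](C(=O)N(C)OC)[C@@H](O[Si](C)(C)C(C)(C)C)C#C[Si](C)(C)C)C(=O)OC(C)(C)C | intermediate
12 | tert-butyl (2E,5R,6R)-6-[(tert-butyldimethylsilyl)oxy]-5-formyl-2-methyl-8-(trimethylsilyl)oct-2-en-7-ynoate | C/C(=C\C[C@@H](C=O)[C@@H](O[Si](C)(C)C(C)(C)C)C#C[Si](C)(C)C)C(=O)OC(C)(C)C | intermediate
13 | 2,2-dimethyl-1,3-dioxan-5-one | CC1(C)OCC(=O)CO1 | starting material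
14 | tert-butyl (2E,5S,6R)-6-[(tert-butyldimethylsilyl)oxy]-5-{(S)-hydroxy[(S)-2,2-dimethyl-5-oxo-1,3-dioxan-4-yl]methyl}-2-methyl-8-(trimethylsilyl)oct-2-en-7-ynoate | C/C(=C\C[C@@H]([C@H](O)[C@@H]1OC(C)(C)OCC1=O)[C@@H](O[Si](C)(C)C(C)(C)C)C#C[Si](C)(C)C)C(=O)OC(C)(C)C | intermediate
15 | tert-butyl (2E,5R,6R)-6-[(tert-butyldimethylsilyl)oxy]-5-{(S)-[(S)-2,2-dimethyl-5-oxo-1,3-dioxan-4-yl][(triethylsilyl)oxy]methyl}-2-methyl-8-(trimethylsilyl)oct-2-en-7-ynoate | C/C(=C\C[C@@H]([C@H](O[Si](CC)(CC)CC)[C@@H]1OC(C)(C)OCC1=O)[C@@H](O[Si](C)(C)C(C)(C)C)C#C[Si](C)(C)C)C(=O)OC(C)(C)C | intermediate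
16 | tert-butyl (2E,5R,6R)-6-[(tert-butyldimethylsilyl)oxy]-5-{(S)-[(R)-2,2-dimethyl-5-methylidene-1,3-dioxan-4-yl][(triethylsilyl)oxy]methyl}-2-methyl-8-(trimethylsilyl)oct-2-en-7-ynoate | C/C(=C\C[C@@H]([C@H](O[Si](CC)(CC)CC)[C@@H]1OC(C)(C)OCC1=C)[C@@H](O[Si](C)(C)C(C)(C)C)C#C[Si](C)(C)C)C(=O)OC(C)(C)C | intermediate
17 | tert-butyl (2E,5R,6R)-6-hydroxy-5-{(S)-hydroxy[(R)-2,2-dimethyl-5-methylidene-1,3-dioxan-4-yl]methyl}-2-methyloct-2-en-7-ynoate | C/C(=C\C[C@@H]([C@H](O)[C@@H]1OC(C)(C)OCC1=C)[C@@H](O)C#C)C(=O)OC(C)(C)C | intermediate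
18 | (R)-2-methyloxirane | C[C@@H]1CO1 | starting material
19 | but-3-en-1-ylmagnesium bromide | C=CCC[Mg]Br | starting material
20 | (R)-hept-6-en-2-ol | C[C@@H](O)CCCC=C | intermediate
21 | tert-butyl (E)-4-[(6R,7R,8S,8aR)-5-ethenyl-6,8-dihydroxy-2,2-dimethyl-6,7,8,8a-tetrahydro-4H-benzo[d][1,3]dioxin-7-yl]-2-methylbut-2-enoate | C/C(=C\C[C@@H]1[C@@H](O)C(C=C)=C2COC(C)(C)O[C@H]2[C@H]1O)C(=O)OC(C)(C)C | intermediate (not isolated)
22 | tert-butyl (E)-4-[(6R,7R,8S,8aR)-6,8-dihydroxy-5-[(1E,6R)-6-hydroxyhept-1-en-1-yl]-2,2-dimethyl-6,7,8,8a-tetrahydro-4H-benzo[d][1,3]dioxin-7-yl]-2-methylbut-2-enoate | C/C(=C\C[C@@H]1[C@@H](O)C(/C=C/CCC[C@@H](C)O)=C2COC(C)(C)O[C@H]2[C@H]1O)C(=O)OC(C)(C)C | intermediate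
23 | tert-butyl (E)-4-[(7S,8S,8aR)-8-hydroxy-5-[(1E,6R)-6-hydroxyhept-1-en-1-yl]-2,2-dimethyl-6-oxo-6,7,8,8a-tetrahydro-4H-benzo[d][1,3]dioxin-7-yl]-2-methylbut-2-enoate | C/C(=C\C[C@@H]1C(=O)C(/C=C/CCC[C@@H](C)O)=C2COC(C)(C)O[C@H]2[C@H]1O)C(=O)OC(C)(C)C | intermediate
24 | pestallic acid O, (E)-4-[(1S,5R,6S)-5,6-dihydroxy-4-(hydroxymethyl)-3-[(1E,6R)-6-hydroxyhept-1-en-1-yl]-2-oxocyclohex-3-en-1-yl]-2-methylbut-2-enoic acid | C/C(=C\C[C@@H]1C(=O)C(/C=C/CCC[C@@H](C)O)=C(CO)[C@@H](O)[C@H]1O)C(=O)O | target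

Total step count: 14. Longest linear sequence: 13 steps (steps 1–10 and 12–14; step 11 makes the side-chain alkene).

Steps most likely to fail

Step 12. The ruthenium vinylcarbene may fail to engage the hindered 1,1-disubstituted alkene and be intercepted by ethylene to an acyclic triene, or it may close in the endo mode to a seven-membered ring; in the second stage the cross-metathesis may stay incomplete or give E/Z mixtures. The fallback sets out from 17 and closes the same C2=C3 bond as an easier trisubstituted alkene, adding the C2 substituent afterwards. Semi-hydrogenation of the alkyne (H2, Pd/CaCO3 poisoned with Pb(OAc)2, quinoline) should give the 1,7-diene diol F1. Diene ring-closing metathesis (second-generation Grubbs catalyst RuCl2(H2IMes)(PCy3)(=CHPh), CH2Cl2, 40 °C) should give the bicyclic cyclohexenediol F2, and MnO2 the enone F3. α-Iodination (I2, pyridine, CH2Cl2) should give the 2-iodoenone F4, and Stille coupling with tributyl(vinyl)stannane (Pd(PPh3)4, CuI, DMF) the 2-vinyl enone F5. Cross-metathesis of F5 with 20 comes back to the route at 23.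

Step 7. Proline may condense with the acceptor aldehyde 12 itself, which would open epimerisation at C6 and β-elimination of the silyloxy group, and turnover with the hindered aldehyde may be slow. The fallback sets out from 12 and 13 and uses a stoichiometric metal enolate under substrate control. Ketone 13 is converted with (c-C6H11)2BCl and Et3N (Et2O, −78 °C) into the dicyclohexylboron enolate F6, which adds to 12 through a closed chair transition state. The ring-locked E-enolate should give the anti aldol, and Felkin–Anh control by the α-stereocentre of 12 should give the same diastereomer; aqueous work-up comes back to the route at 14.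

Step 9. Methylenation of the hindered, doubly α-oxygenated ketone may be sluggish, with competing Lewis-acid cleavage of the triethylsilyl ether or the acetal. The fallback sets out from 15 and uses a two-stage Peterson olefination. Addition of Me3SiCH2Li/CeCl3 (THF, −78 °C) to the ketone should give the β-hydroxysilane F7, and KH (THF, 0 °C) then induces syn-elimination of silanolate, which comes back to the route at 16.

Further compounds
F1 | step 12 | 1,7-diene diol, the 7,8-alkene analogue of 17 | C/C(=C\C[C@@H]([C@H](O)[C@@H]1OC(C)(C)OCC1=C)[C@@H](O)C=C)C(=O)OC(C)(C)C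
F2 | step 12 | bicyclic cyclohexenediol, analogue of 21 with hydrogen on C2 | C/C(=C\C[C@@H]1[C@@H](O)C=C2COC(C)(C)O[C@H]2[C@H]1O)C(=O)OC(C)(C)C
F3 | step 12 | bicyclic enone with hydrogen on C2 | C/C(=C\C[C@@H]1C(=O)C=C2COC(C)(C)O[C@H]2[C@H]1O)C(=O)OC(C)(C)C
F4 | step 12 | 2-iodoenone | C/C(=C\C[C@@H]1C(=O)C(I)=C2COC(C)(C)O[C@H]2[C@H]1O)C(=O)OC(C)(C)C
F5 | step 12 | 2-vinyl enone | C/C(=C\C[C@@H]1C(=O)C(C=C)=C2COC(C)(C)O[C@H]2[C@H]1O)C(=O)OC(C)(C)C
F6 | step 7 | dicyclohexylboron enolate of 13 | CC1(C)OCC(OB(C2CCCCC2)C2CCCCC2)=CO1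
F7 | step 9 | β-hydroxysilane from 15, both epimers at the new carbinol carbon | C/C(=C\C[C@@H]([C@H](O[Si](CC)(CC)CC)[C@@H]1OC(C)(C)OCC1(O)C[Si](C)(C)C)[C@@H](O[Si](C)(C)C(C)(C)C)C#C[Si](C)(C)C)C(=O)OC(C)(C)C
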